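## The problem

- **Structure.** Target 30 is a (3R)-isoflavan. It is a chroman (O1, C2, C3, C4, C4a–C8a) whose ring A carries OMe at C5 and C7 and a prenyl group at C6. Its C3 carries ring B, a 1,4-benzoquinone with C2'=O, prenyl at C3', OH at C4', C5'=O and H at C6'.
- **Stereocentre.** C3 is the only stereocentre, so nothing in the molecule can control it. Its two ring arms (C2H2–O1 and C4H2–C4a) differ only at the β-atom. It must therefore be set by a catalyst or reagent and then carried unchanged.
- **Late lability of C3.** Once ring B is a quinone, C3–H is vinylogously acidic (γ to C5'=O through C6'=C1'). Base or long acid contact late in the route endangers the configuration.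
- **Sensitive groups.** The two prenyl groups exclude hydrogenation of unfunctionalised alkenes, strong acid and electrophilic oxidants. The hydroxyquinone excludes phosphines, amines, reductants and strong base.
- **Ring A versus ring B.** Ring A is a phloroglucinol triether with a free C8–H. It is oxidised and substituted more easily than any benzenoid precursor of ring B, so a late arene-to-quinone oxidation is the weak point of a conventional plan. No cheap arene has the substitution pattern of ring B.
- **Feature that makes the key step possible.** The four contiguous ring-B atoms C2'(=O)–C3'(prenyl)=C4'(O)–C5'(=O) have the pattern of a 3-alkoxy-4-alkylcyclobutene-1,2-dione. The remaining two atoms, C6'(H)=C1', are a terminal alkyne whose propargylic carbon is C3. Ring B is therefore a C4 + C2 sum, reachable by thermal ring expansion at the quinone oxidation level without any oxidant.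
- **Second feature.** Seen from O1, ring A is the phenol 6, which has a mirror plane through C8a and C6. Its two ortho carbons are equivalent, so annulation of the pyran ring needs no regiocontrol.

## Retrosynthesis

**30 ⇒ 29 (O–CMe3 bond at O4').** The vinylogous acid cannot pass through an organolithium addition, so O4' is carried as an ether. tert-Butyl is chosen because it leaves by O–alkyl heterolysis as isobutene under brief mild acid. A methyl or isopropyl ether would need hydroxide (danger to C3–H) or boron halides (danger to the prenyl groups and the aryl methyl ethers). The forward step must be faster than protonation of a trisubstituted alkene.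

**29 ⇒ 26 (key step: cut C1'–C2', reconnect C2'–C5').**
- Ring B is contracted to the 4-alkynyl-4-hydroxycyclobutenone 26, an isomer of 29.
- Cuts at C3–C1' on a finished ring B need either an aryl anion or a quinone electrophile, and both need a later redox correction on ring B.
- This cut delivers the quinone directly, with all five ring-B positions fixed by connectivity.
- 26 comes in one step from two fragments of half size, so ring B is never handled as an arene.
- The forward reaction must close the six-membered and not the five-membered ring, and must leave C3 and both prenyl groups alone.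

**26 ⇒ 16 + 24 (cut C5'–C6').** This is an acetylide addition to a cyclobutenedione. The two carbonyl groups of 24 differ electronically. C1=O is a vinylogous ester; C2=O is ketone-like. The natural site of attack, C2, gives exactly the regiochemistry of the target. The problem divides into a chiral alkyne 16 and an achiral C4 block 24.

**24 ⇒ 22 + 23; 22 ⇒ 18 + 19; 18 ⇒ 17 (cut the C3'–CH2 bond and the prenyl C=C).** Prenyl-metal reagents deliver their γ-carbon to carbonyl groups and would install the reverse-prenyl group. A symmetrical allyl reagent 19 has no such ambiguity, and cross-metathesis with 23 corrects the terminus. The squarate 18 comes from squaric acid 17 in one step.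

**16 ⇒ 15 ⇒ 10 + 11 (cut C3–C1').** The sp3–sp bond is made by a stereospecific 1,2-shift from boron to carbon, followed by elimination. An SN2 displacement at C3 by an acetylide would be overrun by E2 towards the conjugated chromene 9. The boron route has no carbocation or free carbanion at C3 and proceeds with retention.

**10 ⇒ 9 (cut C3–B and C4–H).** The stereocentre is created on the flat chromene 9 by enantioselective borylcupration and protonation. The styrene polarisation puts copper at C4 and boron at C3. The prenyl alkene is not activated and stays out. This replaces hydrogenation, which the prenyl group forbids.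

**9 ⇒ 8 ⇒ 6 + 7 (cut C4–C4a, then O1–C2).** This is a 6-endo hydroarylation of the aryl propargyl ether 8. All three pyran carbons come from propargyl bromide 7. The mirror symmetry of 6 makes the ring closure regiochemically degenerate.

**6 ⇒ 4 ⇒ 1 + 2 (cut C8a–O and C6–CH2).** The phenol oxygen is placed by sterically governed C–H borylation/oxidation at the only unhindered C–H of 4. This position is meta to both methoxy groups, which no electrophilic substitution would reach. Compound 4 comes from directed lithiation of 1 between its methoxy groups and alkylation with 2.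

## Roads not taken

**Alternative 1 (the obvious route).**
- *Cut:* C3–C1' at the sp2 level, H2 across C3=C4, ring B benzenoid until the end.
- *Forward:* sp2–sp2 cross-coupling gives the isoflav-3-ene A1. Asymmetric hydrogenation and deprotection give the resorcinol A2, which is oxidised at C5' (nitrosodisulfonate-type phenol oxidation) to 30.
- *Why the chosen plan is better:* Catalysts that reduce the unfunctionalised trisubstituted C3=C4 bond do not distinguish it from two trisubstituted prenyl alkenes. The prenyl groups would have to be added afterwards, which brings C6/C8 and C3'/C5' regiochemical problems and several extra steps. The last step must also insert oxygen into ring B of A2 while the more electron-rich ring A and two alkenes look on. The chosen plan uses neither hydrogen nor an oxidant.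

**Alternative 2.**
- *Cut:* C3–C1' with ring B as the electrophile (reversed polarity of the aryl partner).
- *Forward:* enamine-catalysed α-arylation of aldehyde A3 with quinone A4. The methoxy group of A4 steers attack to the correct carbon, and the product is trapped as the lactol A5.
- *Why the chosen plan is better:* The bond and the stereocentre form in one catalytic step, but the product is at the wrong oxidation level twice (C2 an aldehyde, ring B a hydroquinone). After reduction, the primary alcohol at C2 faces two phenols, and closure to the five-membered ring with O2' competes with the wanted six-membered closure to O1. Oxidising to the quinone first rules out phosphine-based etherification. C3 is an α-aryl aldehyde centre until C2 is reduced. The chosen plan closes the pyran ring before the stereocentre exists.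

**Alternative 3.**
- *Cut:* C3–C1' from the same boronic ester 10, but to an aryl anion.
- *Forward:* the aryllithium from bromide A6 forms a boronate with 10. An electrophile (N-bromosuccinimide or a high-potential quinone) triggers the 1,2-shift to A7. Ceric oxidative demethylation and acetal removal then give 30.
- *Why the chosen plan is better:* A6 is a pentasubstituted arene that needs its own multistep regiocontrolled synthesis. Both the trigger and the ceric oxidation are electrophilic oxidants that ring A (free C8–H) and the prenyl groups would not escape. The chosen plan uses the same stereospecific boron chemistry to attach only two carbons and builds the rest of ring B under neutral thermal conditions.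

Key step: step 12

Assumption: (S,S)-QuinoxP* is taken to give the (S)-boronate 10. The sense of induction is checked at 10, and the (R,R)-ligand is used instead if it proves opposite; nothing else changes.

## Steps

Step 1
Reactants: 1 1,3-dimethoxybenzene; 2 prenyl bromide (1-bromo-3-methylbut-2-ene)
Product: 4 1,3-dimethoxy-2-(3-methylbut-2-en-1-yl)benzene, via 2,6-dimethoxyphenyllithium 3 (not isolated)
Conditions: n-BuLi, THF, 0 °C to rt; then CuI (10 mol %), 2, −78 °C to rt
Reagents that add atoms: n-butyllithium, [Li]CCCC (lithium of 3 only)
Why: Directed ortho-metalation: the C–H between the two methoxy groups is the most acidic and the lithium is held by both oxygens. Copper-assisted SN2 coupling at the primary allylic carbon gives the linear prenyl arene, which keeps the mirror plane used in steps 2–4.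

Step 2
Reactants: 4 1,3-dimethoxy-2-(3-methylbut-2-en-1-yl)benzene
Product: 6 3,5-dimethoxy-4-(3-methylbut-2-en-1-yl)phenol, via aryl pinacolboronate 5 (not isolated)
Conditions: [Ir(OMe)(cod)]2 (1.5 mol %), dtbpy (3 mol %), B2pin2, THF, 80 °C; then aq. H2O2, NaOH, 0 °C
Reagents that add atoms: bis(pinacolato)diboron, CC1(C)OB(OC1(C)C)B1OC(C)(C)C(C)(C)O1 (boryl group of 5 only); hydrogen peroxide, OO
Why: Sterically governed iridium-catalysed arene C–H borylation followed by C–B oxidation in the same flask. The C–H para to the prenyl group is the only one without an ortho substituent, so oxygen enters meta to both methoxy groups. The hindered trisubstituted alkene should not compete with the arene, and basic peroxide does not epoxidise it.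

Step 3
Reactants: 6 3,5-dimethoxy-4-(3-methylbut-2-en-1-yl)phenol; 7 propargyl bromide
Product: 8 1,3-dimethoxy-2-(3-methylbut-2-en-1-yl)-5-(prop-2-yn-1-yloxy)benzene
Conditions: K2CO3, acetone, reflux
Reagents that add atoms: none
Why: Williamson ether synthesis; the phenoxide is alkylated on oxygen by the unhindered propargylic bromide, which supplies C2, C3 and C4 of the pyran ring.

Step 4
Reactants: 8 1,3-dimethoxy-2-(3-methylbut-2-en-1-yl)-5-(prop-2-yn-1-yloxy)benzene
Product: 9 5,7-dimethoxy-6-(3-methylbut-2-en-1-yl)-2H-chromene
Conditions: Ph3PAuNTf2 (2 mol %), CH2Cl2, rt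
Reagents that add atoms: none
Why: Gold(I)-catalysed intramolecular hydroarylation of an aryl propargyl ether (6-endo-dig), which is fast for electron-rich arenes. The two ortho carbons of 8 are equivalent, so only one chromene can form. The prenyl group sits para to the tether and cannot reach the activated alkyne.

Step 5
Reactants: 9 5,7-dimethoxy-6-(3-methylbut-2-en-1-yl)-2H-chromene
Product: 10 (S)-2-[5,7-dimethoxy-6-(3-methylbut-2-en-1-yl)chroman-3-yl]-4,4,5,5-tetramethyl-1,3,2-dioxaborolane
Conditions: CuCl (5 mol %), (S,S)-QuinoxP* (5 mol %), KOt-Bu (20 mol %), B2pin2, MeOH (2 equiv), THF, 0 °C to rt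
Reagents that add atoms: bis(pinacolato)diboron, CC1(C)OB(OC1(C)C)B1OC(C)(C)C(C)(C)O1
Why: Copper(I)-catalysed enantioselective protoboration of a cyclic cis-β-substituted styrene: L*Cu–Bpin adds syn across C3=C4 with copper at the benzylic C4 and boron at C3, and methanol protonates the C4–Cu bond. C3 is set in the insertion step by the alkene face that the C2-symmetric bisphosphine leaves open. The isolated prenyl alkene is not activated and should not insert.

Step 6
Reactants: 10 (S)-2-[5,7-dimethoxy-6-(3-methylbut-2-en-1-yl)chroman-3-yl]-4,4,5,5-tetramethyl-1,3,2-dioxaborolane; 11 vinyl bromide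
Product: 15 (S)-3-(1-bromovinyl)-5,7-dimethoxy-6-(3-methylbut-2-en-1-yl)chroman, via 1-bromovinyllithium 12 (not isolated), via lithium boronate complex 13 (not isolated), via beta-iodo boronic ester 14 (not isolated)
Conditions: LDA added to 10 + 11, THF, −78 °C (in situ capture); I2 (1.1 equiv), THF, −78 °C; NaOMe, MeOH, −78 °C to rt
Reagents that add atoms: lithium diisopropylamide, CC(C)N([Li])C(C)C (lithium of 12 and 13 only); iodine, II (iodine of 14 only)
Why: Zweifel-type olefination: iodine activates the vinyl group of 13, C3 migrates from boron to carbon with retention at the migrating centre, and methoxide induces anti-elimination of boron and iodine from 14. The spatial arrangement at C3 is unchanged; the descriptor stays S only because the new substituent C(Br)=CH2 now ranks first. Iodine is consumed by the boronate far faster than it can attack the prenyl group or C8.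

Step 7
Reactants: 15 (S)-3-(1-bromovinyl)-5,7-dimethoxy-6-(3-methylbut-2-en-1-yl)chroman
Product: 16 (R)-3-ethynyl-5,7-dimethoxy-6-(3-methylbut-2-en-1-yl)chroman
Conditions: TBAF·3H2O, DMF, 60 °C
Reagents that add atoms: none
Why: Fluoride-mediated anti E2 dehydrobromination of a 2-bromo-1-alkene. The vinylic hydrogen trans to bromine is lost rather than C3–H, so the alkyne and not the allene should form and C3 is not touched. The medium is too weakly basic to open the chroman.

Step 8
Reactants: 17 squaric acid
Product: 18 di-tert-butyl squarate (3,4-di-tert-butoxycyclobut-3-ene-1,2-dione)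
Conditions: t-BuOH, HC(OMe)3, reflux, methanol distilled off
Reagents that add atoms: tert-butanol, CC(C)(C)O
Why: Esterification of the vinylogous diacid in the alcohol as solvent, with the orthoester as water scavenger; this is a standard preparation of squarate esters.

Step 9
Reactants: 18 di-tert-butyl squarate; 19 allylmagnesium bromide
Product: 22 3-allyl-4-tert-butoxycyclobut-3-ene-1,2-dione, via bromomagnesium alkoxide 20 (not isolated), via tertiary trifluoroacetate 21 (not isolated)
Conditions: 19 (1.05 equiv), THF, −78 °C; then (CF3CO)2O, −78 to 0 °C; aq. NaHCO3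
Reagents that add atoms: trifluoroacetic anhydride, O=C(OC(=O)C(F)(F)F)C(F)(F)F (trifluoroacetyl group of 21 only)
Why: 1,2-Addition to one of the two equivalent carbonyl groups, then the standard squarate-to-cyclobutenedione transposition: ionisation of 21 gives an alkoxy-stabilised cyclobutenyl cation that loses the tert-butyl group of the vinylogous oxygen. The symmetrical allyl reagent avoids the α/γ ambiguity of a prenyl metal.

Step 10
Reactants: 22 3-allyl-4-tert-butoxycyclobut-3-ene-1,2-dione; 23 2-methyl-2-butene
Product: 24 3-tert-butoxy-4-(3-methylbut-2-en-1-yl)cyclobut-3-ene-1,2-dione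
Conditions: Grubbs second-generation catalyst (3 mol %), 23 (excess), CH2Cl2, 40 °C
Reagents that add atoms: none
Why: Olefin cross-metathesis of a terminal alkene with 2-methyl-2-butene, the usual allyl-to-prenyl conversion, driven by loss of propene. The tetrasubstituted electron-poor ring alkene is inert to the catalyst.

Step 11
Reactants: 16 (R)-3-ethynyl-5,7-dimethoxy-6-(3-methylbut-2-en-1-yl)chroman; 24 3-tert-butoxy-4-(3-methylbut-2-en-1-yl)cyclobut-3-ene-1,2-dione
Product: 26 3-tert-butoxy-4-{[(R)-5,7-dimethoxy-6-(3-methylbut-2-en-1-yl)chroman-3-yl]ethynyl}-4-hydroxy-2-(3-methylbut-2-en-1-yl)cyclobut-2-en-1-one (both carbinol epimers), via lithium acetylide 25 (not isolated)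
Conditions: n-BuLi (1.0 equiv), THF, −78 °C; cannulated into 24, THF, −78 °C; aq. NH4Cl at −78 °C
Reagents that add atoms: n-butyllithium, [Li]CCCC (lithium of 25 only)
Why: 1,2-Addition of a lithium acetylide to a cyclobutenedione. C1=O of 24 is a vinylogous ester deactivated by the tert-butoxy group, so attack should occur at the ketone-like C2=O next to C–Ot-Bu, which fixes the substitution pattern of ring B. The new carbinol centre forms unselectively and is erased in step 12.

Step 12
Reactants: 26 3-tert-butoxy-4-{[(R)-5,7-dimethoxy-6-(3-methylbut-2-en-1-yl)chroman-3-yl]ethynyl}-4-hydroxy-2-(3-methylbut-2-en-1-yl)cyclobut-2-en-1-one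
Product: 29 2-tert-butoxy-5-[(R)-5,7-dimethoxy-6-(3-methylbut-2-en-1-yl)chroman-3-yl]-3-(3-methylbut-2-en-1-yl)cyclohexa-2,5-diene-1,4-dione, via enynylketene 27 (not isolated), via ring-closed diradical 28 (not isolated)
Conditions: degassed toluene (0.02 M), 110 °C
Reagents that add atoms: none
Why: Moore rearrangement (thermal ring expansion of a 4-alkynyl-4-hydroxycyclobutenone), closely precedented for alkyl-terminated alkynes and for tert-butoxy-substituted cyclobutenones that carry trisubstituted alkenes. The C1–C4 bond of the four-membered ring opens by a conrotatory 4π electrocyclic reaction in which the donor OH rotates outward, so the alkynyl group of 27 lies cis to the ketene. The ketene carbon (future C2') then bonds to the distal alkyne carbon (future C1') in an enyne-ketene cycloaromatisation that closes the six-membered ring B and gives 28, with a phenoxyl oxygen at C2' and a σ-radical at C6'. Transfer of the hydroxyl hydrogen from O5' to C6' gives the quinone directly, without any oxidant. Six- rather than five-membered closure is needed, and the alkyl terminus (C3) secures it because it does not stabilise the exocyclic vinyl radical of the five-ring path. The positions of prenyl, Ot-Bu, H and C3 on ring B follow from the connectivity of 26 and cannot scramble. No stereocentre is created: the carbinol carbon becomes C5'=O, so both epimers of 26 converge on one product, and C3 is a spectator in a neutral aprotic medium. The C3' prenyl group is tethered by one carbon to the ketene, so an internal [2+2] would need a prohibitively strained bicycle.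

Step 13
Reactants: 29 2-tert-butoxy-5-[(R)-5,7-dimethoxy-6-(3-methylbut-2-en-1-yl)chroman-3-yl]-3-(3-methylbut-2-en-1-yl)cyclohexa-2,5-diene-1,4-dione
Product: 30 5-[(R)-5,7-dimethoxy-6-(3-methylbut-2-en-1-yl)chroman-3-yl]-2-hydroxy-3-(3-methylbut-2-en-1-yl)cyclohexa-2,5-diene-1,4-dione (target)
Conditions: CF3CO2H (10 equiv), CH2Cl2 (dilute), 0 °C, short contact; pH 7 buffer
Reagents that add atoms: none
Why: O–alkyl (AAL1) cleavage of a vinylogous tert-butyl ester: protonation at C2'=O makes O4'–CMe3 heterolysis easy and isobutene is lost. This is precedented for tert-butoxyquinones bearing trisubstituted alkenes. It should outrun protonation of the prenyl groups, and it leaves the aryl methyl ethers and C3 unchanged.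

## Compound list

1 | 1,3-dimethoxybenzene | COc1cccc(OC)c1 | starting material
2 | prenyl bromide | CC(C)=CCBr | starting material
3 | 2,6-dimethoxyphenyllithium | COc1cccc(OC)c1[Li] | intermediate
4 | 1,3-dimethoxy-2-(3-methylbut-2-en-1-yl)benzene | COc1cccc(OC)c1CC=C(C)C | intermediate
5 | 2-[3,5-dimethoxy-4-(3-methylbut-2-en-1-yl)phenyl]-4,4,5,5-tetramethyl-1,3,2-dioxaborolane | COc1cc(B2OC(C)(C)C(C)(C)O2)cc(OC)c1CC=C(C)C | intermediate
6 | 3,5-dimethoxy-4-(3-methylbut-2-en-1-yl)phenol | COc1cc(O)cc(OC)c1CC=C(C)C | intermediate
7 | propargyl bromide | C#CCBr | starting material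
8 | 1,3-dimethoxy-2-(3-methylbut-2-en-1-yl)-5-(prop-2-yn-1-yloxy)benzene | COc1cc(OCC#C)cc(OC)c1CC=C(C)C | intermediate
9 | 5,7-dimethoxy-6-(3-methylbut-2-en-1-yl)-2H-chromene | COc1cc2c(c(OC)c1CC=C(C)C)C=CCO2 | intermediate
10 | (S)-chroman-3-yl pinacolboronate | COc1cc2c(c(OC)c1CC=C(C)C)C[C@H](B1OC(C)(C)C(C)(C)O1)CO2 | intermediate
11 | vinyl bromide | C=CBr | starting material
12 | 1-bromovinyllithium | C=C(Br)[Li] | intermediate
13 | lithium (1-bromovinyl)[(S)-chroman-3-yl]pinacolatoborate | [Li+].COc1cc2c(c(OC)c1CC=C(C)C)C[C@H]([B-]1(C(Br)=C)OC(C)(C)C(C)(C)O1)CO2 | intermediate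
14 | 1-bromo-1-[(S)-chroman-3-yl]-2-iodoethyl pinacolboronate (side-chain centre undefined) | COc1cc2c(c(OC)c1CC=C(C)C)C[C@H](C(Br)(CI)B1OC(C)(C)C(C)(C)O1)CO2 | intermediate
15 | (S)-3-(1-bromovinyl)-5,7-dimethoxy-6-(3-methylbut-2-en-1-yl)chroman | COc1cc2c(c(OC)c1CC=C(C)C)C[C@H](C(Br)=C)CO2 | intermediate
16 | (R)-3-ethynyl-5,7-dimethoxy-6-(3-methylbut-2-en-1-yl)chroman | COc1cc2c(c(OC)c1CC=C(C)C)C[C@H](C#C)CO2 | intermediate
17 | squaric acid | OC1=C(O)C(=O)C1=O | starting material
18 | di-tert-butyl squarate | CC(C)(C)OC1=C(OC(C)(C)C)C(=O)C1=O | intermediate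
19 | allylmagnesium bromide | C=CC[Mg]Br | starting material
20 | bromomagnesium 1-allyl-2,3-di-tert-butoxy-4-oxocyclobut-2-en-1-olate (racemic) | [Br-].[Mg+2].[O-]C1(CC=C)C(=O)C(OC(C)(C)C)=C1OC(C)(C)C | intermediate
21 | 1-allyl-2,3-di-tert-butoxy-4-oxocyclobut-2-en-1-yl trifluoroacetate (racemic) | C=CCC1(OC(=O)C(F)(F)F)C(=O)C(OC(C)(C)C)=C1OC(C)(C)C | intermediate
22 | 3-allyl-4-tert-butoxycyclobut-3-ene-1,2-dione | C=CCC1=C(OC(C)(C)C)C(=O)C1=O | intermediate
23 | 2-methyl-2-butene | CC=C(C)C | starting material
24 | 3-tert-butoxy-4-(3-methylbut-2-en-1-yl)cyclobut-3-ene-1,2-dione | CC(C)=CCC1=C(OC(C)(C)C)C(=O)C1=O | intermediate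
25 | lithium acetylide of 16 | COc1cc2c(c(OC)c1CC=C(C)C)C[C@H](C#C[Li])CO2 | intermediate
26 | 4-alkynyl-3-tert-butoxy-4-hydroxy-2-prenylcyclobut-2-en-1-one, (R) at chroman C3, both carbinol epimers | COc1cc2c(c(OC)c1CC=C(C)C)C[C@H](C#CC1(O)C(=O)C(CC=C(C)C)=C1OC(C)(C)C)CO2 | intermediate
27 | enynylketene (alkynyl cis to the ketene-bearing carbon) | COc1cc2c(c(OC)c1CC=C(C)C)C[C@H](C#C/C(O)=C(\C(CC=C(C)C)=C=O)OC(C)(C)C)CO2 | intermediate
28 | ring-closed diradical (phenoxyl at C2', σ-radical at C6') | COc1cc2c(c(OC)c1CC=C(C)C)C[C@H](c1[c]c(O)c(OC(C)(C)C)c(CC=C(C)C)c1[O])CO2 | intermediate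
29 | (R)-tert-butoxyquinone | COc1cc2c(c(OC)c1CC=C(C)C)C[C@H](C1=CC(=O)C(OC(C)(C)C)=C(CC=C(C)C)C1=O)CO2 | intermediate
30 | CNP0241224.1, (3R)-isoflavan hydroxyquinone | COc1cc2c(c(OC)c1CC=C(C)C)C[C@H](C1=CC(=O)C(O)=C(CC=C(C)C)C1=O)CO2 | target

## Step count and risk

Total: 13 steps. Longest linear sequence: 10 steps (1–7, then 11–13). The side branch is steps 8–10. C3 is set in step 5, transferred with retention in step 6, and is a spectator afterwards.

**Step 12 (key step).**
- *What may go wrong:* diversion of the enynylketene into five-membered closure; capture of the C6' σ-radical by 1,5-hydrogen abstraction from C2–H or C4–H of the chroman before the hydroxyl hydrogen arrives; thermal loss of the tert-butyl group followed by side reactions of the free vinylogous acid.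
- *Fallback (closed-shell ring expansion in place of the diradical one):* it sets out from 16 and 24 and returns at 29. Hydrozirconation of 16 with the Schwartz reagent and iodinolysis give the (E)-vinyl iodide F1. Iodine–lithium exchange (t-BuLi, −78 °C) and addition to 24 give the 4-alkenyl-4-hydroxycyclobutenone F2. At 80–110 °C this opens to a dienylketene that closes by 6π electrocyclisation and tautomerises to the hydroquinone F3. Ag2O in ether oxidises F3 to 29; this oxidant is mild enough for ring A and the prenyl groups.

**Step 5.**
- *What may go wrong:* reversed borylcupration (copper at C3) followed by β-elimination of the aryloxide and ring opening; sluggish insertion because the trialkoxy-substituted styrene is a poor acceptor for a nucleophilic boryl-copper; insufficient facial selectivity.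
- *Fallback (electrophilic, reagent-controlled hydroboration):* it sets out from 9 and returns at 10. Brown asymmetric hydroboration with (−)-diisopinocampheylborane from (+)-α-pinene (THF, −25 °C) should give the trialkylborane F4. The electron-rich ring A and the allylic oxygen both direct boron to C3. The bulky reagent prefers the cis-disubstituted alkene to the prenyl group, and the analogy with simple cis-alkenes predicts the required face. Acetaldehyde expels both pinene units to give the diethyl boronate F5, and pinacol converts this to 10.

**Step 6.**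
- *What may go wrong:* anti-elimination of the aryloxide from the boronate complex, since an equatorial C3–B bond is antiperiplanar to C2–O1; decomposition of the bromovinyllithium before capture; iodination of ring A at C8 by excess iodine.
- *Fallback (no tetracoordinate boron at C3):* it sets out from 6 and returns at 16.
  - ortho-Formylation (MgCl2, Et3N, paraformaldehyde) gives the salicylaldehyde F6.
  - Acrolein with K2CO3 (oxa-Michael/aldol condensation) gives the chromene-3-carbaldehyde F7.
  - NaBH4/CeCl3 gives the allylic alcohol F8.
  - Hydroxyl-directed asymmetric hydrogenation with Ru(OAc)2(BINAP) spares remote trisubstituted alkenes. With the BINAP antipode chosen accordingly, it gives the (R)-alcohol F9.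
  - Dess–Martin oxidation gives the aldehyde F10, which is taken on at once under the base-free first stage of the Corey–Fuchs reaction (CBr4, PPh3) to the dibromoalkene F11.
  - n-BuLi then gives 16.

**Step 11.**
- *What may go wrong:* proton transfer from the doubly activated CH2 of 24 (allylic and vinylogously α to C2=O) to the acetylide instead of addition; attack at the wrong carbonyl, favoured by the bulk of the tert-butoxy group.
- *Fallback (ring B built without its prenyl group, which is added last):* it sets out from 18 and 25 and returns at 30. Reduction of 18 with LiAlH(Ot-Bu)3 and acid work-up give the tert-butyl semisquarate F12. Addition of 25 gives the cyclobutenone F13. Thermolysis as in step 12 gives the quinone F14, and CF3CO2H gives the hydroxyquinone F15. Its lithium salt is C-alkylated at C3' with 2 (LiH, DMSO), the alkylation type known from hydroxynaphthoquinones, to give 30.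

**Step 13.**
- *What may go wrong:* acid-induced addition of the liberated O4'–H to the neighbouring prenyl group (pyran formation); alkylation of C8 by the tert-butyl cation; slow acid-catalysed tautomerisation through a quinone methide with erosion at C3.
- *Fallback (cleavage at the ring carbon instead of at the alkyl carbon):* it sets out from 29 and returns at 30. Aqueous LiOH in THF at 0 °C adds to C4' and expels tert-butoxide by addition–elimination. The resulting hydroxyquinone anion is less prone to lose C3–H, and the mixture is acidified cold to pH 4.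

## Further compounds

F1 | step 12 | (R)-3-[(E)-2-iodovinyl]-5,7-dimethoxy-6-(3-methylbut-2-en-1-yl)chroman | COc1cc2c(c(OC)c1CC=C(C)C)C[C@H](/C=C/I)CO2
F2 | step 12 | 4-[(E)-2-((R)-chroman-3-yl)vinyl]-3-tert-butoxy-4-hydroxy-2-prenylcyclobut-2-en-1-one (both carbinol epimers) | COc1cc2c(c(OC)c1CC=C(C)C)C[C@H](/C=C/C1(O)C(=O)C(CC=C(C)C)=C1OC(C)(C)C)CO2
F3 | step 12 | 2-tert-butoxy-5-[(R)-chroman-3-yl]-3-prenylbenzene-1,4-diol | COc1cc2c(c(OC)c1CC=C(C)C)C[C@H](c1cc(O)c(OC(C)(C)C)c(CC=C(C)C)c1O)CO2
F4 | step 5 | [(S)-5,7-dimethoxy-6-prenylchroman-3-yl]diisopinocampheylborane (Ipc from (+)-α-pinene) | COc1cc2c(c(OC)c1CC=C(C)C)C[C@H](B([C@@H]1C[C@@H]3C[C@H]([C@H]1C)C3(C)C)[C@@H]1C[C@@H]3C[C@H]([C@H]1C)C3(C)C)CO2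
F5 | step 5 | diethyl [(S)-5,7-dimethoxy-6-prenylchroman-3-yl]boronate | COc1cc2c(c(OC)c1CC=C(C)C)C[C@H](B(OCC)OCC)CO2
F6 | step 6 | 2-hydroxy-4,6-dimethoxy-5-(3-methylbut-2-en-1-yl)benzaldehyde | COc1cc(O)c(C=O)c(OC)c1CC=C(C)C
F7 | step 6 | 5,7-dimethoxy-6-(3-methylbut-2-en-1-yl)-2H-chromene-3-carbaldehyde | COc1cc2c(c(OC)c1CC=C(C)C)C=C(C=O)CO2
F8 | step 6 | [5,7-dimethoxy-6-(3-methylbut-2-en-1-yl)-2H-chromen-3-yl]methanol | COc1cc2c(c(OC)c1CC=C(C)C)C=C(CO)CO2
F9 | step 6 | [(R)-5,7-dimethoxy-6-(3-methylbut-2-en-1-yl)chroman-3-yl]methanol | COc1cc2c(c(OC)c1CC=C(C)C)C[C@H](CO)CO2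
F10 | step 6 | (S)-5,7-dimethoxy-6-(3-methylbut-2-en-1-yl)chroman-3-carbaldehyde | COc1cc2c(c(OC)c1CC=C(C)C)C[C@H](C=O)CO2
F11 | step 6 | (R)-3-(2,2-dibromovinyl)-5,7-dimethoxy-6-(3-methylbut-2-en-1-yl)chroman | COc1cc2c(c(OC)c1CC=C(C)C)C[C@H](C=C(Br)Br)CO2
F12 | step 11 | 3-tert-butoxycyclobut-3-ene-1,2-dione | CC(C)(C)OC1=CC(=O)C1=O
F13 | step 11 | 3-tert-butoxy-4-{[(R)-chroman-3-yl]ethynyl}-4-hydroxycyclobut-2-en-1-one (both carbinol epimers) | COc1cc2c(c(OC)c1CC=C(C)C)C[C@H](C#CC1(O)C(=O)C=C1OC(C)(C)C)CO2
F14 | step 11 | 2-tert-butoxy-5-[(R)-chroman-3-yl]cyclohexa-2,5-diene-1,4-dione | COc1cc2c(c(OC)c1CC=C(C)C)C[C@H](C1=CC(=O)C(OC(C)(C)C)=CC1=O)CO2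
F15 | step 11 | 5-[(R)-chroman-3-yl]-2-hydroxycyclohexa-2,5-diene-1,4-dione | COc1cc2c(c(OC)c1CC=C(C)C)C[C@H](C1=CC(=O)C(O)=CC1=O)CO2
F0 | step 13 | none | none
A1 | alternative 1 | 3-[2,4-bis(methoxymethoxy)-3-prenylphenyl]-5,7-dimethoxy-6-prenyl-2H-chromene | COc1cc2c(c(OC)c1CC=C(C)C)C=C(c1ccc(OCOC)c(CC=C(C)C)c1OCOC)CO2
A2 | alternative 1 | 4-[(R)-5,7-dimethoxy-6-prenylchroman-3-yl]-2-prenylbenzene-1,3-diol | COc1cc2c(c(OC)c1CC=C(C)C)C[C@H](c1ccc(O)c(CC=C(C)C)c1O)CO2
A3 | alternative 2 | 3-[2-(tert-butyldimethylsilyloxy)-4,6-dimethoxy-5-prenylphenyl]propanal | O=CCCc1c(O[Si](C)(C)C(C)(C)C)cc(OC)c(CC=C(C)C)c1OC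
A4 | alternative 2 | 2-methoxy-3-prenylcyclohexa-2,5-diene-1,4-dione | COC1=C(CC=C(C)C)C(=O)C=CC1=O
A5 | alternative 2 | 3-(arylmethyl)-6-methoxy-7-prenyl-2,3-dihydrobenzofuran-2,5-diol (lactol, anomeric centre undefined) | COc1cc(O[Si](C)(C)C(C)(C)C)c(C[C@@H]2c3cc(O)c(OC)c(CC=C(C)C)c3OC2O)c(OC)c1CC=C(C)C
A6 | alternative 3 | 1-bromo-2,5-dimethoxy-4-(methoxymethoxy)-3-prenylbenzene | COc1cc(Br)c(OC)c(CC=C(C)C)c1OCOC
A7 | alternative 3 | (R)-3-[2,5-dimethoxy-4-(methoxymethoxy)-3-prenylphenyl]-5,7-dimethoxy-6-prenylchroman | COc1cc2c(c(OC)c1CC=C(C)C)C[C@H](c1cc(OC)c(OCOC)c(CC=C(C)C)c1OC)CO2
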